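The route rests on disconnecting the C4–C5 bond of ring A together with the C9–C10 bond of ring B (labdane numbering), which unfolds the decalin into an acyclic (E,E)-diene β-keto ester. The key step exploits the 1,3-dioxygen pattern around quaternary C4 (O on C3, aldehyde C19) and the 1,5-relationship of the C5=C10 and C8=C9 alkenes: manganese triacetate oxidises the keto ester to a C4 radical that joins the like-polarised alkene carbon C5, and the cascade closes rings A and B and sets C4, C5, C9 and C10 in one operation. An 8-phenylmenthyl ester controls the absolute sense; geranylacetone supplies the diene.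

Key step: step 6

Remarks on the chemistry
- Numbering and faces: labdane numbering is used (ring A = C1–C5 and C10; ring B = C5–C10; C17 on C8; methyl C18 and carbon C19 on C4; methyl C20 on C10; side chain C11–C16). α is the face of the C10 methyl group, β the face of H5. The target is 2β,3β-diacetoxy, 4β-methyl, 4α (axial) formyl, H5β, H9β, 10α-methyl.
- Assumption: the (1S,2R,5S)-8-phenylmenthyl ester is taken to direct the first ring closure to the 10α-methyl series drawn; should the sense be the reverse, the (1R,2S,5R) auxiliary is used and nothing else changes.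
- Assumption: (E)-geranylacetone is used as the single (E) isomer.

Step 1
Reactants: 1 (E)-geranylacetone
Product: 2 2-[(3E)-4,8-dimethylnona-3,7-dien-1-yl]-2-methyl-1,3-dioxolane
Conditions: HOCH2CH2OH, PPTS (cat.), benzene, reflux (Dean–Stark)
Reagents that add atoms: ethylene glycol OCCO
Why: Acid-catalysed ketalisation with azeotropic removal of water masks the methyl ketone as a dioxolane for the enolate and hydride steps ahead, and the mild acid leaves the trisubstituted alkenes untouched.

Step 2
Reactants: 2 dioxolane of geranylacetone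
Product: 3 (2E,6E)-2,6-dimethyl-9-(2-methyl-1,3-dioxolan-2-yl)nona-2,6-dien-1-ol
Conditions: SeO2 (cat.), t-BuOOH, salicylic acid (cat.), CH2Cl2, 0 → 25 °C
Reagents that add atoms: tert-butyl hydroperoxide CC(C)(C)OO; selenium dioxide O=[Se]=O (catalytic oxygen carrier)
Why: Riley allylic oxidation (ene reaction then [2,3]-sigmatropic shift) should hydroxylate the (E)-methyl group of the terminal trisubstituted alkene selectively, giving the (E)-allylic alcohol.

Step 3
Reactants: 3 (E,E)-allylic alcohol
Product: 4 2-[(3E,7E)-9-bromo-4,8-dimethylnona-3,7-dien-1-yl]-2-methyl-1,3-dioxolane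
Conditions: CBr4, PPh3, CH2Cl2, 0 °C
Reagents that add atoms: carbon tetrabromide BrC(Br)(Br)Br
Why: Appel bromination under neutral conditions should convert the primary allylic alcohol into the bromide without allylic transposition or loss of the dioxolane.

Step 4
Reactants: 5 (+)-8-phenylmenthol; 6 ethyl 2-methyl-3-oxobutanoate
Product: 7 (1S,2R,5S)-8-phenylmenthyl 2-methyl-3-oxobutanoate (both C2 epimers)
Conditions: DMAP (cat.), toluene, reflux, EtOH distilled off
Reagents that add atoms: none
Why: DMAP-catalysed transesterification of a β-keto ester (through the acylketene) installs the chiral ester, and the epimeric α-carbon is of no consequence because it later becomes the radical centre.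

Step 5
Reactants: 7 8-phenylmenthyl 2-methylacetoacetate; 4 allylic bromide
Product: 9 (1S,2R,5S)-8-phenylmenthyl (6E,10E)-2,6,10-trimethyl-13-(2-methyl-1,3-dioxolan-2-yl)-3-oxotrideca-6,10-dienoate (both C2 epimers), via dilithium dienolate 8 (not isolated)
Conditions: LDA (2.1 equiv), THF, 0 °C; then 4, −78 → 0 °C
Reagents that add atoms: none
Why: γ-Alkylation of a β-keto ester dianion: the more reactive terminal carbanion should displace the primary allylic bromide in an SN2 sense, leaving both (E)-alkenes intact.

Step 6
Reactants: 9 polyene β-keto ester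
Product: 10 bicyclic keto ester (trans-decalin; C3 ketone; 4β-methyl; 4α axial CO2-(8-phenylmenthyl) as C19; 10α-methyl; H5β; H9β; exocyclic C8=C17 methylene; 9α side chain CH2CH2C(OCH2CH2O)CH3)
Conditions: Mn(OAc)3·2H2O (2.2 equiv), Cu(OAc)2·H2O (1 equiv), degassed EtOH, 25 °C
Reagents that add atoms: none
Why: Mn(OAc)3 oxidises the enolised β-keto ester to the electrophilic C4 radical, which adds to C5 of the electron-rich C5=C10 alkene; the tertiary C10 radical then adds to C9, and the tertiary C8 radical is oxidised by Cu(OAc)2 with loss of a C17 hydrogen, the closest known reaction type being the manganese triacetate-mediated oxidative free-radical polycyclization of unsaturated β-keto esters. Ring A closes 6-endo-trig through the C4–C5 bond and ring B closes 6-endo-trig through the C9–C10 bond. The chair–chair arrangement of the two (E)-alkenes should give the trans ring fusion (C10 methyl anti to H5) and place H9 anti to the C10 methyl, while the ester on C4 should end axial, cis to the C10 methyl, as is usual for 2-methyl-3-oxo esters in this reaction. The absolute sense comes from the 8-phenylmenthyl ester, whose phenyl ring covers one face of the C4 radical so that C5 bonds from the open face. The step needs 6-endo over 5-exo closure, secured by the methyl-bearing alkene carbons C10 and C8 that become tertiary radicals, and no over-oxidation, secured by the absence of a hydrogen on C4 in the product. Ethanol is chosen over acetic acid to spare the dioxolane, and the regiochemistry of the final hydrogen loss is not critical because step 7 converges the alkene isomers.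

Step 7
Reactants: 10 exocyclic alkene
Product: 11 C7=C8 isomer of 10 (8-methyl, trisubstituted ring-B alkene; all else unchanged)
Conditions: CoCl(C32H46N2O2), the chloro cobalt complex of N,N'-bis(3,5-di-tert-butylsalicylidene)ethane-1,2-diamine (3 mol%), PhSiH3 (6 mol%), benzene, 25 °C
Reagents that add atoms: none
Why: Cobalt-hydride hydrogen-atom-transfer isomerisation of a 1,1-disubstituted alkene: reversible H-atom addition to C17 gives the tertiary C8 radical, and loss of the less hindered C7 hydrogen should give the trisubstituted C7=C8 alkene and stop there, because trisubstituted alkenes are poor H-atom acceptors for this catalyst.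

Step 8
Reactants: 11 C7=C8 keto ester
Product: 12 2β-hydroxy-3-ketone (equatorial 2β-OH; all else as 11)
Conditions: KHMDS, THF, −78 °C; then 2-(phenylsulfonyl)-3-phenyloxaziridine, −78 °C
Reagents that add atoms: 2-(phenylsulfonyl)-3-phenyloxaziridine O=S(=O)(c1ccccc1)N1OC1c1ccccc1
Why: Davis enolate hydroxylation: the ketone can enolise only towards C2 because C4 is quaternary, and the oxaziridine should attack the potassium enolate from the β face, opposite the axial C10 methyl and the axial C4 ester, setting the equatorial 2β-hydroxyl.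

Step 9
Reactants: 12 2β-hydroxy-3-ketone
Product: 13 2β,3β-diol 8-phenylmenthyl ester (axial 3β-OH cis to 2β-OH)
Conditions: L-Selectride (LiBH(s-Bu)3), THF, −78 → 0 °C
Reagents that add atoms: none
Why: Bulky-hydride reduction under steric approach control: the tri-sec-butylborohydride should attack the C3 carbonyl along the equatorial trajectory, avoiding the 1,3-diaxial H1β and H5β, and so give the axial 3β-alcohol, as known for 4,4-disubstituted 3-oxo terpenoids, while the hindered ester is untouched.

Step 10
Reactants: 13 2β,3β-diol ester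
Product: 15 2β,3β,19-triol methyl ketone (9α side chain CH2CH2COCH3), via triol dioxolane 14 (not isolated)
Conditions: LiAlH4, THF, 0 °C → reflux; then 1 M HCl, THF/H2O, 25 °C
Reagents that add atoms: water O
Why: Hydride reduction of the hindered ester releases the auxiliary and gives the C19 carbinol, and the acidic work-up hydrolyses the dioxolane to the methyl ketone; no stereocentre is touched.

Step 11
Reactants: 15 triol methyl ketone
Product: 17 (2E)-enoic acid triol (side chain CH2CH2C(CH3)=CHCO2H), via ethyl enoate 16 (not isolated)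
Conditions: (i-PrO)2P(O)CH2CO2Et, NaH (pre-formed anion), THF, 0 → 50 °C; then LiOH, MeOH/H2O, 50 °C; 1 M HCl to pH 3
Reagents that add atoms: ethyl 2-(diisopropoxyphosphoryl)acetate CCOC(=O)CP(=O)(OC(C)C)OC(C)C; lithium hydroxide [Li+].[OH-]
Why: Horner–Wadsworth–Emmons olefination of the methyl ketone with a diisopropyl phosphonate should favour the (E)-trisubstituted enoate (a minor Z isomer would be removed by chromatography), and saponification in the same flask gives the acid; the stabilised phosphonate anion does not deprotonate the free hydroxyls.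

Step 12
Reactants: 17 triol acid
Product: 18 2β,3β-dihydroxy-19-aldehyde acid
Conditions: TEMPO (20 mol%), PhI(OAc)2 (1.2 equiv), CH2Cl2, 25 °C
Reagents that add atoms: none
Why: Oxoammonium (TEMPO) oxidation is selective for primary over secondary alcohols, so only the C19 carbinol should be oxidised, and it stops at the aldehyde in the absence of water; C4 is quaternary, so no epimerisation is possible.

Step 13
Reactants: 18 dihydroxy aldehyde acid
Product: 19 target, (2E)-5-[(1R,4aS,5S,6R,7S,8aS)-6,7-diacetoxy-5-formyl-2,5,8a-trimethyl-1,4,4a,5,6,7,8,8a-octahydronaphthalen-1-yl]-3-methylpent-2-enoic acid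
Conditions: Ac2O, pyridine, DMAP (cat.), 25 °C; aqueous work-up
Reagents that add atoms: acetic anhydride CC(=O)OC(C)=O
Why: DMAP-catalysed acetylation should esterify the equatorial 2β- and the axial 3β-hydroxyl; the mixed anhydride formed at the carboxylic acid is hydrolysed on aqueous work-up and the non-enolisable aldehyde is inert.

Compound list
1 | (E)-geranylacetone, (5E)-6,10-dimethylundeca-5,9-dien-2-one | CC(=O)CC/C=C(C)/CCC=C(C)C | starting material
2 | 2-[(3E)-4,8-dimethylnona-3,7-dien-1-yl]-2-methyl-1,3-dioxolane | CC1(CC/C=C(C)/CCC=C(C)C)OCCO1 | intermediate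
3 | (2E,6E)-2,6-dimethyl-9-(2-methyl-1,3-dioxolan-2-yl)nona-2,6-dien-1-ol | CC1(CC/C=C(C)/CC/C=C(C)/CO)OCCO1 | intermediate
4 | 2-[(3E,7E)-9-bromo-4,8-dimethylnona-3,7-dien-1-yl]-2-methyl-1,3-dioxolane | CC1(CC/C=C(C)/CC/C=C(C)/CBr)OCCO1 | intermediate
5 | (+)-8-phenylmenthol, (1S,2R,5S)-5-methyl-2-(2-phenylpropan-2-yl)cyclohexan-1-ol | O[C@H]1C[C@@H](C)CC[C@@H]1C(C)(C)c1ccccc1 | starting material
6 | ethyl 2-methyl-3-oxobutanoate (racemic) | CCOC(=O)C(C)C(C)=O | starting material
7 | (1S,2R,5S)-8-phenylmenthyl 2-methyl-3-oxobutanoate (both C2 epimers) | CC(=O)C(C)C(=O)O[C@H]1C[C@@H](C)CC[C@@H]1C(C)(C)c1ccccc1 | intermediate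
8 | dilithium dienolate of 7 | [Li+].[Li+].C=C([O-])C(C)=C([O-])O[C@H]1C[C@@H](C)CC[C@@H]1C(C)(C)c1ccccc1 | intermediate (not isolated)
9 | (1S,2R,5S)-8-phenylmenthyl (6E,10E)-2,6,10-trimethyl-13-(2-methyl-1,3-dioxolan-2-yl)-3-oxotrideca-6,10-dienoate (both C2 epimers) | CC1(CC/C=C(C)/CC/C=C(C)/CCC(=O)C(C)C(=O)O[C@H]2C[C@@H](C)CC[C@@H]2C(C)(C)c2ccccc2)OCCO1 | intermediate
10 | bicyclic keto ester: trans-decalin, C3 ketone, 4β-methyl, 4α (axial) 8-phenylmenthyl ester (C19), 10α-methyl, H5β, H9β, exocyclic C8=C17, 9α-CH2CH2C(OCH2CH2O)CH3 | C1C[C@@]2(C)[C@H](CCC3(C)OCCO3)C(=C)CC[C@@H]2[C@](C)(C(=O)O[C@H]3C[C@@H](C)CC[C@@H]3C(C)(C)c3ccccc3)C1=O | intermediate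
11 | C7=C8 isomer of 10 (8-methyl, trisubstituted ring-B alkene) | C1C[C@@]2(C)[C@H](CCC3(C)OCCO3)C(C)=CC[C@@H]2[C@](C)(C(=O)O[C@H]3C[C@@H](C)CC[C@@H]3C(C)(C)c3ccccc3)C1=O | intermediate
12 | 2β-hydroxy-3-ketone derived from 11 (equatorial 2β-OH) | O[C@H]1C[C@@]2(C)[C@H](CCC3(C)OCCO3)C(C)=CC[C@@H]2[C@](C)(C(=O)O[C@H]3C[C@@H](C)CC[C@@H]3C(C)(C)c3ccccc3)C1=O | intermediate
13 | 2β,3β-diol 8-phenylmenthyl ester (3β-OH axial) | O[C@H]1C[C@@]2(C)[C@H](CCC3(C)OCCO3)C(C)=CC[C@@H]2[C@](C)(C(=O)O[C@H]3C[C@@H](C)CC[C@@H]3C(C)(C)c3ccccc3)[C@H]1O | intermediate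
14 | 2β,3β,19-triol with dioxolane side chain | O[C@H]1C[C@@]2(C)[C@H](CCC3(C)OCCO3)C(C)=CC[C@@H]2[C@](C)(CO)[C@H]1O | intermediate (not isolated)
15 | 2β,3β,19-triol methyl ketone (9α-CH2CH2COCH3) | O[C@H]1C[C@@]2(C)[C@H](CCC(C)=O)C(C)=CC[C@@H]2[C@](C)(CO)[C@H]1O | intermediate
16 | ethyl (2E)-enoate of the 2β,3β,19-triol | O[C@H]1C[C@@]2(C)[C@H](CC/C(C)=C/C(=O)OCC)C(C)=CC[C@@H]2[C@](C)(CO)[C@H]1O | intermediate (not isolated)
17 | (2E)-enoic acid 2β,3β,19-triol | O[C@H]1C[C@@]2(C)[C@H](CC/C(C)=C/C(=O)O)C(C)=CC[C@@H]2[C@](C)(CO)[C@H]1O | intermediate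
18 | 2β,3β-dihydroxy-19-aldehyde (2E)-enoic acid | O[C@H]1C[C@@]2(C)[C@H](CC/C(C)=C/C(=O)O)C(C)=CC[C@@H]2[C@](C)(C=O)[C@H]1O | intermediate
19 | (2E)-5-[(1R,4aS,5S,6R,7S,8aS)-6,7-diacetoxy-5-formyl-2,5,8a-trimethyl-1,4,4a,5,6,7,8,8a-octahydronaphthalen-1-yl]-3-methylpent-2-enoic acid | CC(=O)O[C@H]1C[C@@]2(C)[C@H](CC/C(C)=C/C(=O)O)C(C)=CC[C@@H]2[C@](C)(C=O)[C@H]1OC(C)=O | target

Total step count: 13. Longest linear sequence: 12 steps (1 to 19 through steps 1–3 and 5–13; step 4 prepares the auxiliary ester 7).

Steps most likely to fail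

Step 6. The oxidative cascade may be intercepted before ring B closes (oxidation of the tertiary C10 radical), the dioxolane may suffer under the acidic oxidising medium, and the ester auxiliary may give only partial facial control. Diastereomers that differ in facial sense still carry the auxiliary and would be separated by chromatography. The fallback replaces the stoichiometric oxidant by an iodine atom-transfer radical chain, so that no oxidant competes for the intermediate radicals. It sets out from 9: iodination with NaH and N-iodosuccinimide (THF, 0 °C) would give the 2-iodo β-keto ester F1. Irradiation with (Bu3Sn)2 (10 mol%) in benzene at 80 °C would close rings A and B by the same two 6-endo additions and end by iodine transfer, giving the tertiary C8 iodide F2. Elimination with DBU (toluene, 25 °C) would return to the route at 10, accompanied by some 11, and step 7 converges both on 11.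

Step 9. Hydride delivery may occur from the axial (β) direction and give the equatorial 3α-alcohol, that is the trans-diol. The fallback sets the C3 configuration by intramolecular hydride delivery from the C19 hydroxyl, which sits on the α face. It sets out from 11: TBSOTf and Et3N (CH2Cl2, 0 °C) would give the silyl enol ether F3. LiAlH4 (THF, reflux, non-acidic work-up) would reduce the ester and release the auxiliary, giving the C19 alcohol F4. Rubottom oxidation with dimethyldioxirane (acetone/CH2Cl2, −78 °C) would attack the enol ether from the β face and, after silyl migration, give the 2β-silyloxy-19-hydroxy-3-ketone F5. Evans–Saksena reduction with Me4NBH(OAc)3 (MeCN/AcOH, −20 °C) would deliver hydride from the C19 oxygen to the α face of C3 and give the 2β-silyloxy-3β,19-diol F6. Bu4NF (THF) would then return to the route at 14, which is hydrolysed to 15 with 1 M HCl as in step 10.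

Step 12. Oxidation of the hindered neopentyl C19 carbinol may be slow, so that oxidation or glycol cleavage of the cis-2,3-diol competes. The fallback protects the diol instead of relying on chemoselectivity. It sets out from 17: 2,2-dimethoxypropane and PPTS (acetone, 25 °C) would give the 2β,3β-acetonide F7; the trans-diaxial C3–O and C4–C19 bonds cannot be bridged, so only the cis-diol reacts. Dess–Martin periodinane (NaHCO3, CH2Cl2) would give the acetonide aldehyde F8. AcOH/H2O (40 °C) would remove the acetonide and return to the route at 18.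

Further compounds
F1 | step 6 | (1S,2R,5S)-8-phenylmenthyl (6E,10E)-2-iodo-2,6,10-trimethyl-13-(2-methyl-1,3-dioxolan-2-yl)-3-oxotrideca-6,10-dienoate (both C2 epimers) | CC1(CC/C=C(C)/CC/C=C(C)/CCC(=O)C(C)(I)C(=O)O[C@H]2C[C@@H](C)CC[C@@H]2C(C)(C)c2ccccc2)OCCO1
F2 | step 6 | 8-iodo-8-methyl bicyclic keto ester with the ring system and stereocentres of 10 (both C8 epimers) | C1C[C@@]2(C)[C@H](CCC3(C)OCCO3)C(C)(I)CC[C@@H]2[C@](C)(C(=O)O[C@H]3C[C@@H](C)CC[C@@H]3C(C)(C)c3ccccc3)C1=O
F3 | step 9 | tert-butyldimethylsilyl enol ether of 11 (C2=C3, silyloxy on C3) | CC(C)(C)[Si](C)(C)OC1=CC[C@@]2(C)[C@H](CCC3(C)OCCO3)C(C)=CC[C@@H]2[C@]1(C)C(=O)O[C@H]1C[C@@H](C)CC[C@@H]1C(C)(C)c1ccccc1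
F4 | step 9 | C19 primary alcohol of the silyl enol ether (auxiliary removed) | CC(C)(C)[Si](C)(C)OC1=CC[C@@]2(C)[C@H](CCC3(C)OCCO3)C(C)=CC[C@@H]2[C@]1(C)CO
F5 | step 9 | 2β-(tert-butyldimethylsilyloxy)-19-hydroxy-3-ketone with dioxolane side chain | CC(C)(C)[Si](C)(C)O[C@H]1C[C@@]2(C)[C@H](CCC3(C)OCCO3)C(C)=CC[C@@H]2[C@](C)(CO)C1=O
F6 | step 9 | 2β-(tert-butyldimethylsilyloxy)-3β,19-diol with dioxolane side chain | CC(C)(C)[Si](C)(C)O[C@H]1C[C@@]2(C)[C@H](CCC3(C)OCCO3)C(C)=CC[C@@H]2[C@](C)(CO)[C@H]1O
F7 | step 12 | 2β,3β-O-isopropylidene acetal of 17 | CC1(C)O[C@H]2C[C@@]3(C)[C@H](CC/C(C)=C/C(=O)O)C(C)=CC[C@@H]3[C@](C)(CO)[C@H]2O1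
F8 | step 12 | 2β,3β-O-isopropylidene acetal of 18 | CC1(C)O[C@H]2C[C@@]3(C)[C@H](CC/C(C)=C/C(=O)O)C(C)=CC[C@@H]3[C@](C)(C=O)[C@H]2O1
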